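The seven-membered ring (C3a, C4, C5, C6, C7, C8, C8a, azulene numbering) carries its C6=C7 olefin between C5 and C8, the pattern left by a vinylcyclopropane [5+2] cycloaddition. The route therefore rests on one rhodium-catalysed intramolecular [5+2] step that joins the two-carbon unit C3a–C4, an (E)-enol 4-silyloxybenzoate, to the five-carbon unit C5–C8a, masked as a cis-2-isopropenyl-1-methylcyclopropane, and forms C4–C5 and C3a–C8a together. It closes both rings and sets C3a, C4 and C8a, with the trans fusion, from an acyclic precursor whose C1–C3 tether already carries both carbinol centres.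

Key step: step 9

Assumption: the O-silylated 4-hydroxybenzoic acid used in step 8 is taken as a purchasable building block.

Step 1
Reactants: 1 methacrolein (2-methylprop-2-enal); 2 ethyl 2-[bis(2,2,2-trifluoroethoxy)phosphoryl]propanoate
Product: 4 ethyl (2Z)-2,4-dimethylpenta-2,4-dienoate, via potassium phosphonate carbanion 3 (not isolated)
Conditions: KN(SiMe3)2, 18-crown-6, THF, −78 °C; then 1
Reagents that add atoms: none
Why: Still–Gennari olefination, in which the electron-poor trifluoroethyl phosphonate eliminates from the kinetic adduct and should give the Z enoate with the ester cis to the isopropenyl group.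

Step 2
Reactants: 4 ethyl (2Z)-2,4-dimethylpenta-2,4-dienoate
Product: 5 (2Z)-2,4-dimethylpenta-2,4-dien-1-ol
Conditions: iBu2AlH (2.2 equiv), CH2Cl2, −78 → 0 °C
Reagents that add atoms: none
Why: 1,2-reduction of the unsaturated ester to the allylic alcohol by the aluminium hydride, with the olefin geometry untouched.

Step 3
Reactants: 5 (2Z)-2,4-dimethylpenta-2,4-dien-1-ol
Product: 6 [(1R,2R)-1-methyl-2-(prop-1-en-2-yl)cyclopropyl]methanol (CH2OH and isopropenyl cis)
Conditions: Et2Zn, CH2I2, DME, (4S,5S)-2-butyl-N,N,N′,N′-tetramethyl-1,3,2-dioxaborolane-4,5-dicarboxamide (1.2 equiv), CH2Cl2, −10 → 20 °C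
Reagents that add atoms: diiodomethane C(I)I
Why: Charette asymmetric Simmons–Smith cyclopropanation, in which the zinc alkoxide bound to the chiral boronate delivers methylene only to the allylic olefin and to one face of it, so the Z geometry fixes the cis relation and the (4S,5S) ligand should set the (1R,2R) configuration (C8a of the target).

Step 4
Reactants: 6 [(1R,2R)-1-methyl-2-(prop-1-en-2-yl)cyclopropyl]methanol
Product: 7 (1R,2R)-1-methyl-2-(prop-1-en-2-yl)cyclopropane-1-carbaldehyde
Conditions: Dess–Martin periodinane, NaHCO3, CH2Cl2, 0 °C; used crude at once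
Reagents that add atoms: none
Why: Dess–Martin oxidation under buffered conditions; the α-carbon is quaternary and cannot epimerise, and the aldehyde is kept cold and used directly because cis-2-alkenylcyclopropane carbaldehydes can equilibrate with dihydrooxepines by a reversible retro-Claisen shift.

Step 5
Reactants: 7 (1R,2R)-1-methyl-2-(prop-1-en-2-yl)cyclopropane-1-carbaldehyde; 8 3-methylbutan-2-one
Product: 10 (5S)-5-hydroxy-2-methyl-5-[(1R,2R)-1-methyl-2-(prop-1-en-2-yl)cyclopropyl]pentan-3-one, via lithium enolate 9 (not isolated)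
Conditions: LiN(iPr)2, THF, −78 °C; then 7, −78 °C
Reagents that add atoms: none
Why: Aldol addition of the kinetic lithium enolate through a closed six-membered transition state; the aldehyde should react in its bisected conformer with the carbonyl oxygen eclipsing the C–CH3 bond, and attack from the side of the ring CH2, away from the cis isopropenyl group, sets the (5S) carbinol (C1 of the target).

Step 6
Reactants: 10 (5S)-5-hydroxy-2-methyl-5-[(1R,2R)-1-methyl-2-(prop-1-en-2-yl)cyclopropyl]pentan-3-one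
Product: 11 (1S,3R)-1-[(1R,2R)-1-methyl-2-(prop-1-en-2-yl)cyclopropyl]-3-(propan-2-yl)pent-4-yne-1,3-diol
Conditions: HC≡CMgBr (4 equiv), THF/CH2Cl2, −78 → −30 °C
Reagents that add atoms: ethynylmagnesium bromide C#C[Mg]Br
Why: Chelation-controlled Grignard addition: the magnesium alkoxide formed by the first equivalent chelates the ketone in a half-chair six-membered ring with the cyclopropyl group pseudo-equatorial, and axial attack on the face away from that group should give the 1,3-anti diol, that is the (3R) tertiary carbinol (C3 of the target).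

Step 7
Reactants: 11 (1S,3R)-1-[(1R,2R)-1-methyl-2-(prop-1-en-2-yl)cyclopropyl]-3-(propan-2-yl)pent-4-yne-1,3-diol
Product: 13 potassium [(1E,3R,5S)-3,5-dihydroxy-5-[(1R,2R)-1-methyl-2-(prop-1-en-2-yl)cyclopropyl]-3-(propan-2-yl)pent-1-en-1-yl]trifluoroborate, via pinacol alkenylboronate 12 (not isolated)
Conditions: B2pin2 (1.1 equiv), CuCl (5 mol%), Xantphos (6 mol%), NaOtBu (10 mol%), MeOH (2 equiv), THF, 20 °C; then KHF2, MeOH/H2O, 20 °C
Reagents that add atoms: bis(pinacolato)diboron CC1(C)OB(OC1(C)C)B2OC(C)(C)C(C)(C)O2; potassium hydrogen difluoride [K+].[F-].F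
Why: Copper-catalysed protoboration, in which syn addition of a copper–boryl species with boron on the terminal carbon and protonolysis by methanol give the E-alkenylboronate, which KHF2 converts into the trifluoroborate without touching the free diol.

Step 8
Reactants: 13 potassium [(1E,3R,5S)-3,5-dihydroxy-5-[(1R,2R)-1-methyl-2-(prop-1-en-2-yl)cyclopropyl]-3-(propan-2-yl)pent-1-en-1-yl]trifluoroborate; 14 4-[(tert-butyldimethylsilyl)oxy]benzoic acid
Product: 15 (1E,3R,5S)-3,5-dihydroxy-5-[(1R,2R)-1-methyl-2-(prop-1-en-2-yl)cyclopropyl]-3-(propan-2-yl)pent-1-en-1-yl 4-[(tert-butyldimethylsilyl)oxy]benzoate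
Conditions: 14 (1.5 equiv), CuBr (10 mol%), DMAP (20 mol%), 4 Å molecular sieves, O2 (1 atm), MeCN, 40 °C
Reagents that add atoms: none
Why: Chan–Lam-type oxidative copper-catalysed C–O coupling of an alkenyltrifluoroborate with a carboxylic acid, which keeps the E geometry and in which the acid is far more reactive than the hindered secondary and tertiary hydroxyl groups.

Step 9
Reactants: 15 (1E,3R,5S)-3,5-dihydroxy-5-[(1R,2R)-1-methyl-2-(prop-1-en-2-yl)cyclopropyl]-3-(propan-2-yl)pent-1-en-1-yl 4-[(tert-butyldimethylsilyl)oxy]benzoate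
Product: 16 (1S,3R,3aS,4S,8aR)-1,3-dihydroxy-6,8a-dimethyl-3-(propan-2-yl)-1,2,3,3a,4,5,8,8a-octahydroazulen-4-yl 4-[(tert-butyldimethylsilyl)oxy]benzoate (trans-fused)
Conditions: [Rh(CO)2Cl]2 (5 mol%), toluene (0.02 M), 90 °C
Reagents that add atoms: none
Why: Monovalent rhodium opens the cyclopropane at the C7–C8a bond to a σ-alkyl/π-allyl trivalent rhodium species, the tethered enol ester inserts into the Rh–C8a bond (C3a–C8a, five-membered ring by 5-exo migratory insertion), and reductive elimination of C4 with the far allyl terminus C5 contracts the eight-membered rhodacycle to the seven-membered ring (C4–C5), a net [5+2] cycloaddition that leaves the C6=C7 olefin. The closest known reaction type is the rhodium-catalysed intramolecular [5+2] cycloaddition of cis-2-ene-vinylcyclopropanes, in which the alkene is tethered to the ring carbon; known cases carry terminal alkenes and a CH ring carbon, so the 1,2-disubstituted enol ester and the fully substituted C8a are the extrapolation. C8a is controlled by the cyclopropane, because ring opening and insertion both go with retention, and C4 relative to C3a by the E geometry of the enol ester, because both bonds form on one face of the alkene, which places H-3a and the aroyloxy group cis. C3a relative to C8a is controlled by the cis relation of tether and isopropenyl group: the alkene must bind on the rhodium face next to the allyl terminus and insert anti to the C8a methyl group, so that C8 and H-3a end up syn and the ring fusion trans. The step needs cleavage of C7–C8a instead of C7–C8 and insertion faster than β-hydride loss from the tertiary alkylrhodium; the cis tether, whose alkene and two hydroxyl donors hold rhodium at C8a and whose geminal substitution at C3 favours ring closure, is what should secure both.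

Step 10
Reactants: 16 (1S,3R,3aS,4S,8aR)-1,3-dihydroxy-6,8a-dimethyl-3-(propan-2-yl)-1,2,3,3a,4,5,8,8a-octahydroazulen-4-yl 4-[(tert-butyldimethylsilyl)oxy]benzoate
Product: 17 (1S,3R,3aS,4S,8aR)-1-(acetyloxy)-3-hydroxy-6,8a-dimethyl-3-(propan-2-yl)-1,2,3,3a,4,5,8,8a-octahydroazulen-4-yl 4-[(tert-butyldimethylsilyl)oxy]benzoate
Conditions: Ac2O, pyridine, DMAP (cat.), CH2Cl2, 0 → 20 °C
Reagents that add atoms: acetic anhydride CC(=O)OC(C)=O
Why: DMAP-catalysed acylation that distinguishes the secondary C1 hydroxyl from the tertiary C3 hydroxyl; the acetate is introduced only now so that no β-acetoxy group sits next to the rhodium-bound C8a in step 9.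

Step 11
Reactants: 17 (1S,3R,3aS,4S,8aR)-1-(acetyloxy)-3-hydroxy-6,8a-dimethyl-3-(propan-2-yl)-1,2,3,3a,4,5,8,8a-octahydroazulen-4-yl 4-[(tert-butyldimethylsilyl)oxy]benzoate
Product: 18 (1S,3R,3aS,4S,8aR)-1-(acetyloxy)-3-hydroxy-6,8a-dimethyl-3-(propan-2-yl)-1,2,3,3a,4,5,8,8a-octahydroazulen-4-yl 4-hydroxybenzoate (CNP0275279.1)
Conditions: Bu4NF, AcOH (1:1), THF, 0 °C
Reagents that add atoms: none
Why: Fluoride cleavage of the aryl silyl ether, buffered with acetic acid so that the phenoxide formed does not attack the acetate or the benzoate.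

Compound list
1 | methacrolein (2-methylprop-2-enal) | CC(=C)C=O | starting material
2 | ethyl 2-[bis(2,2,2-trifluoroethoxy)phosphoryl]propanoate | CCOC(=O)C(C)P(=O)(OCC(F)(F)F)OCC(F)(F)F | starting material
3 | potassium salt of the α-carbanion of 2 | CCOC(=O)[C-](C)P(=O)(OCC(F)(F)F)OCC(F)(F)F.[K+] | intermediate (not isolated)
4 | ethyl (2Z)-2,4-dimethylpenta-2,4-dienoate | CCOC(=O)/C(C)=C\C(C)=C | intermediate
5 | (2Z)-2,4-dimethylpenta-2,4-dien-1-ol | OC/C(C)=C\C(C)=C | intermediate
6 | [(1R,2R)-1-methyl-2-(prop-1-en-2-yl)cyclopropyl]methanol | OC[C@]1(C)C[C@@H]1C(C)=C | intermediate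
7 | (1R,2R)-1-methyl-2-(prop-1-en-2-yl)cyclopropane-1-carbaldehyde | O=C[C@]1(C)C[C@@H]1C(C)=C | intermediate
8 | 3-methylbutan-2-one | CC(C)C(C)=O | starting material
9 | lithium 3-methylbut-1-en-2-olate | [Li+].[O-]C(=C)C(C)C | intermediate (not isolated)
10 | (5S)-5-hydroxy-2-methyl-5-[(1R,2R)-1-methyl-2-(prop-1-en-2-yl)cyclopropyl]pentan-3-one | CC(C)C(=O)C[C@H](O)[C@]1(C)C[C@@H]1C(C)=C | intermediate
11 | (1S,3R)-1-[(1R,2R)-1-methyl-2-(prop-1-en-2-yl)cyclopropyl]-3-(propan-2-yl)pent-4-yne-1,3-diol | C#C[C@](O)(C(C)C)C[C@H](O)[C@]1(C)C[C@@H]1C(C)=C | intermediate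
12 | (1S,3R,4E)-1-[(1R,2R)-1-methyl-2-(prop-1-en-2-yl)cyclopropyl]-3-(propan-2-yl)-5-(4,4,5,5-tetramethyl-1,3,2-dioxaborolan-2-yl)pent-4-ene-1,3-diol | CC1(C)OB(/C=C/[C@](O)(C(C)C)C[C@H](O)[C@]2(C)C[C@@H]2C(C)=C)OC1(C)C | intermediate (not isolated)
13 | potassium [(1E,3R,5S)-3,5-dihydroxy-5-[(1R,2R)-1-methyl-2-(prop-1-en-2-yl)cyclopropyl]-3-(propan-2-yl)pent-1-en-1-yl]trifluoroborate | [K+].F[B-](F)(F)/C=C/[C@](O)(C(C)C)C[C@H](O)[C@]1(C)C[C@@H]1C(C)=C | intermediate
14 | 4-[(tert-butyldimethylsilyl)oxy]benzoic acid | CC(C)(C)[Si](C)(C)Oc1ccc(cc1)C(O)=O | starting material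
15 | (1E,3R,5S)-3,5-dihydroxy-5-[(1R,2R)-1-methyl-2-(prop-1-en-2-yl)cyclopropyl]-3-(propan-2-yl)pent-1-en-1-yl 4-[(tert-butyldimethylsilyl)oxy]benzoate | CC(C)(C)[Si](C)(C)Oc1ccc(cc1)C(=O)O/C=C/[C@](O)(C(C)C)C[C@H](O)[C@]2(C)C[C@@H]2C(C)=C | intermediate
16 | (1S,3R,3aS,4S,8aR)-1,3-dihydroxy-6,8a-dimethyl-3-(propan-2-yl)-1,2,3,3a,4,5,8,8a-octahydroazulen-4-yl 4-[(tert-butyldimethylsilyl)oxy]benzoate | O[C@H]1C[C@@](O)(C(C)C)[C@@H]2[C@@H](OC(=O)c3ccc(O[Si](C)(C)C(C)(C)C)cc3)CC(C)=CC[C@@]12C | intermediate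
17 | (1S,3R,3aS,4S,8aR)-1-(acetyloxy)-3-hydroxy-6,8a-dimethyl-3-(propan-2-yl)-1,2,3,3a,4,5,8,8a-octahydroazulen-4-yl 4-[(tert-butyldimethylsilyl)oxy]benzoate | CC(=O)O[C@H]1C[C@@](O)(C(C)C)[C@@H]2[C@@H](OC(=O)c3ccc(O[Si](C)(C)C(C)(C)C)cc3)CC(C)=CC[C@@]12C | intermediate
18 | (1S,3R,3aS,4S,8aR)-1-(acetyloxy)-3-hydroxy-6,8a-dimethyl-3-(propan-2-yl)-1,2,3,3a,4,5,8,8a-octahydroazulen-4-yl 4-hydroxybenzoate | CC(=O)O[C@H]1C[C@@](O)(C(C)C)[C@@H]2[C@@H](OC(=O)c3ccc(O)cc3)CC(C)=CC[C@@]12C | target

Total step count: 11. Longest linear sequence: 11 steps (1 and 2 to 18).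

Steps most likely to fail

1. Step 9. After the cyclopropane opens, β-hydride loss from the tertiary alkylrhodium or cleavage of the other ring bond may outrun insertion of the donor-substituted, 1,2-disubstituted enol ester, and the γ-hydroxy enol ester may ionise or transfer its acyl group at 90 °C. The fallback changes the 2π partner and builds the C4–O bond after the rings. It sets out from 12, isolated instead of being converted into 13, and comes back at 17. The same rhodium catalyst applied to the E-alkenylboronate should give, by the same stereochemical course, (1S,3R,3aR,4S,8aR)-6,8a-dimethyl-3-(propan-2-yl)-4-(4,4,5,5-tetramethyl-1,3,2-dioxaborolan-2-yl)-1,2,3,3a,4,5,8,8a-octahydroazulene-1,3-diol F1. Ac2O/pyridine/DMAP acetylates its secondary C1 hydroxyl to the corresponding 1-acetate F2. NaBO3·4H2O in THF/H2O oxidises the C–B bond with retention to (1S,3R,3aS,4S,8aR)-3,4-dihydroxy-6,8a-dimethyl-3-(propan-2-yl)-1,2,3,3a,4,5,8,8a-octahydroazulen-1-yl acetate F3. Esterification of the C4 hydroxyl of F3 with 14 (EDC·HCl, DMAP, CH2Cl2) gives 17.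

2. Step 6. The addition may run through a non-chelated magnesium aldolate, which erodes the 1,3-induction, and the aldolate may fragment by retro-aldol cleavage. The fallback enforces chelation on a neutral β-alkoxy ketone. It sets out from 10 and comes back at 11. 4-Methoxybenzyl trichloroacetimidate with catalytic La(OTf)3 gives (5S)-5-[(4-methoxyphenyl)methoxy]-2-methyl-5-[(1R,2R)-1-methyl-2-(prop-1-en-2-yl)cyclopropyl]pentan-3-one F4. Precomplexation with MgBr2·OEt2 in CH2Cl2 at −78 °C and addition of HC≡CMgBr (bidentate chelate in a non-coordinating solvent, no alkoxide that could fragment) should give (3R,5S)-5-[(4-methoxyphenyl)methoxy]-5-[(1R,2R)-1-methyl-2-(prop-1-en-2-yl)cyclopropyl]-3-(propan-2-yl)pent-1-yn-3-ol F5. DDQ in CH2Cl2/pH 7 buffer removes the benzyl ether and gives 11.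

3. Step 5. Facial selectivity of the enolate addition rests on one conformer of the aldehyde and may be poor, and part of 7 may be lost to its dihydrooxepine valence isomer before it reacts. The fallback sets the carbinol by catalyst control and does not isolate the aldehyde. It sets out from 6 and comes back at 10. TEMPO/PhI(OAc)2 in MeCN/H2O oxidises 6 to (1R,2R)-1-methyl-2-(prop-1-en-2-yl)cyclopropane-1-carboxylic acid F6. Activation with carbonyldiimidazole and C-acylation of Mg(O2CCH2CO2Et)2 with loss of CO2 gives ethyl 3-[(1R,2R)-1-methyl-2-(prop-1-en-2-yl)cyclopropyl]-3-oxopropanoate F7. Noyori asymmetric hydrogenation with [RuCl2((R)-BINAP)] (H2 4 atm, EtOH, 80 °C; unactivated olefins are expected to survive at this pressure) should give ethyl (3S)-3-hydroxy-3-[(1R,2R)-1-methyl-2-(prop-1-en-2-yl)cyclopropyl]propanoate F8. MeNH(OMe)·HCl/iPrMgCl converts F8 into (3S)-3-hydroxy-N-methoxy-N-methyl-3-[(1R,2R)-1-methyl-2-(prop-1-en-2-yl)cyclopropyl]propanamide F9, and iPrMgCl then gives 10.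

Further compounds
F1 | step 9 | (1S,3R,3aR,4S,8aR)-6,8a-dimethyl-3-(propan-2-yl)-4-(4,4,5,5-tetramethyl-1,3,2-dioxaborolan-2-yl)-1,2,3,3a,4,5,8,8a-octahydroazulene-1,3-diol | O[C@H]1C[C@@](O)(C(C)C)[C@@H]2[C@@H](B3OC(C)(C)C(C)(C)O3)CC(C)=CC[C@@]12C
F2 | step 9 | (1S,3R,3aR,4S,8aR)-3-hydroxy-6,8a-dimethyl-3-(propan-2-yl)-4-(4,4,5,5-tetramethyl-1,3,2-dioxaborolan-2-yl)-1,2,3,3a,4,5,8,8a-octahydroazulen-1-yl acetate | CC(=O)O[C@H]1C[C@@](O)(C(C)C)[C@@H]2[C@@H](B3OC(C)(C)C(C)(C)O3)CC(C)=CC[C@@]12C
F3 | step 9 | (1S,3R,3aS,4S,8aR)-3,4-dihydroxy-6,8a-dimethyl-3-(propan-2-yl)-1,2,3,3a,4,5,8,8a-octahydroazulen-1-yl acetate | CC(=O)O[C@H]1C[C@@](O)(C(C)C)[C@@H]2[C@@H](O)CC(C)=CC[C@@]12C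
F4 | step 6 | (5S)-5-[(4-methoxyphenyl)methoxy]-2-methyl-5-[(1R,2R)-1-methyl-2-(prop-1-en-2-yl)cyclopropyl]pentan-3-one | CC(C)C(=O)C[C@H](OCc1ccc(OC)cc1)[C@]2(C)C[C@@H]2C(C)=C
F5 | step 6 | (3R,5S)-5-[(4-methoxyphenyl)methoxy]-5-[(1R,2R)-1-methyl-2-(prop-1-en-2-yl)cyclopropyl]-3-(propan-2-yl)pent-1-yn-3-ol | C#C[C@](O)(C(C)C)C[C@H](OCc1ccc(OC)cc1)[C@]2(C)C[C@@H]2C(C)=C
F6 | step 5 | (1R,2R)-1-methyl-2-(prop-1-en-2-yl)cyclopropane-1-carboxylic acid | OC(=O)[C@]1(C)C[C@@H]1C(C)=C
F7 | step 5 | ethyl 3-[(1R,2R)-1-methyl-2-(prop-1-en-2-yl)cyclopropyl]-3-oxopropanoate | CCOC(=O)CC(=O)[C@]1(C)C[C@@H]1C(C)=C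
F8 | step 5 | ethyl (3S)-3-hydroxy-3-[(1R,2R)-1-methyl-2-(prop-1-en-2-yl)cyclopropyl]propanoate | CCOC(=O)C[C@H](O)[C@]1(C)C[C@@H]1C(C)=C
F9 | step 5 | (3S)-3-hydroxy-N-methoxy-N-methyl-3-[(1R,2R)-1-methyl-2-(prop-1-en-2-yl)cyclopropyl]propanamide | CON(C)C(=O)C[C@H](O)[C@]1(C)C[C@@H]1C(C)=C
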